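The route disconnects the B3–B4 bond of the cyclopentane ring B, where B1 is the spiro carbon shared with ring A, B2 the isopropyl-bearing CH and B5 pinane C2. B3 and B4 are the only neighbouring CH2 pair of that ring and sit between the B2 methine and the quaternary pinane carbon. A ring-closing metathesis makes this bond in one operation, away from both crowded centres, after the stereocentres at pinane C2 (cuprate addition) and B2 (Ireland–Claisen transfer) are in place. The precursor is a methyl hex-4-enoate with a vinyl group on pinane C2 and an (E)-propenyl group on B2. Ring A is afterwards built on the B1 ester.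

Key step: step 9

Remarks on the chemistry:
- Labels: ring A is the six-membered ring made of B1 and five further carbons, called ring A positions 1 to 5. Position 1 is the C=O between B1 and position 2, position 2 is C–CH3, position 3 is C–OCH3, position 4 is C(CH3)2 and position 5 is the C=O between position 4 and B1.
- Stereochemical bookkeeping: the target has the (1R,5R)-pinane skeleton of (+)-β-pinene. At pinane C2, B1 lies on the side of the gem-dimethyl bridge (C6) and B4 on the side of the CH2 bridge (C7). On ring B the position 5 carbonyl of ring A is trans and the position 1 carbonyl cis to the B2 isopropyl group. The (R)-allylic alcohol is the enantiomer that gives (S)-B2 through a chair Ireland–Claisen transition state.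
- Assumption: lithium, sodium, potassium and magnesium enolates and catalyst-bound species are treated as transient forms of the numbered compounds; silylated and acylated covalent intermediates that persist in the flask are numbered.

## Route

Step 1
Reactants: 1 (+)-β-pinene
Product: 2 (−)-nopinone [(1S,5R)-6,6-dimethylbicyclo[3.1.1]heptan-2-one]
Conditions: RuCl3·xH2O (2 mol %), NaIO4 (2.2 equiv), MeCN/EtOAc/H2O, 0 °C → rt
Reagents that add atoms: sodium periodate, [Na+].[O-]I(=O)(=O)=O
Why: Catalytic ruthenium tetroxide, regenerated by periodate, should cleave the exocyclic 1,1-disubstituted alkene to the ketone (oxidative alkene cleavage) without touching the saturated bicycle or its two bridgehead stereocentres.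

Step 2
Reactants: 2 (−)-nopinone; 3 triethyl phosphonoacetate
Product: 4 ethyl (2E)-2-[(1S,5R)-6,6-dimethylbicyclo[3.1.1]heptan-2-ylidene]acetate
Conditions: NaH, THF, 0 °C → 65 °C
Reagents that add atoms: none
Why: The Horner–Wadsworth–Emmons reaction of the sodium phosphonate carbanion with the moderately hindered ketone should give the trisubstituted enoate; its alkene geometry does not matter because both isomers converge in step 3.

Step 3
Reactants: 4 ethyl (2E)-2-[(1S,5R)-6,6-dimethylbicyclo[3.1.1]heptan-2-ylidene]acetate
Product: 6 ethyl 2-[(1S,2R,5R)-2-ethenyl-6,6-dimethylbicyclo[3.1.1]heptan-2-yl]acetate, via silyl ketene acetal 5 (not isolated)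
Conditions: CH2=CHMgBr (3 equiv), CuBr·SMe2 (0.2 equiv), Me3SiCl (3 equiv), THF, −78 → 0 °C; then 1 M HCl
Reagents that add atoms: vinylmagnesium bromide, C=C[Mg]Br
Why: Copper-catalysed conjugate addition of the vinyl Grignard reagent, accelerated by Me3SiCl trapping of the enolate, should deliver the vinyl group to pinane C2 from the face of the CH2 bridge (C7), because the inner methyl group of the gem-dimethyl bridge (C6) blocks the other face; this sets the quaternary stereocentre with the acetate arm on the C6 side, and the silyl ketene acetal is hydrolysed on acidic work-up.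

Step 4
Reactants: 6 ethyl 2-[(1S,2R,5R)-2-ethenyl-6,6-dimethylbicyclo[3.1.1]heptan-2-yl]acetate
Product: 7 2-[(1S,2R,5R)-2-ethenyl-6,6-dimethylbicyclo[3.1.1]heptan-2-yl]acetic acid
Conditions: LiOH·H2O, THF/MeOH/H2O, 60 °C; then 1 M HCl
Reagents that add atoms: lithium hydroxide, [Li+].[OH-]
Why: Saponification of an ethyl ester whose carbonyl is one CH2 away from the quaternary carbon should proceed normally, and the vinyl group and the stereocentres are inert to hydroxide.

Step 5
Reactants: 8 (E)-5-methylhex-3-en-2-one
Product: 9 (2R,3E)-5-methylhex-3-en-2-ol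
Conditions: (S)-2-methyl-CBS-oxazaborolidine (0.1 equiv), catecholborane (1.5 equiv), toluene, −78 °C; then H2O
Reagents that add atoms: none
Why: In the Corey–Bakshi–Shibata reduction the alkenyl group takes the place of the large ketone substituent, so the (S)-oxazaborolidine should give the (R)-carbinol by 1,2-hydride delivery in the same sense as with aryl methyl ketones, and the low temperature suppresses hydroboration of the alkene.

Step 6
Reactants: 7 2-[(1S,2R,5R)-2-ethenyl-6,6-dimethylbicyclo[3.1.1]heptan-2-yl]acetic acid; 9 (2R,3E)-5-methylhex-3-en-2-ol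
Product: 10 (2R,3E)-5-methylhex-3-en-2-yl 2-[(1S,2R,5R)-2-ethenyl-6,6-dimethylbicyclo[3.1.1]heptan-2-yl]acetate
Conditions: DCC, DMAP (0.1 equiv), CH2Cl2, 0 °C → rt
Reagents that add atoms: none
Why: Steglich esterification through the O-acylisourea and the acylpyridinium ion should acylate the secondary allylic alcohol with retention at the carbinol carbon, since the C–O bond of the alcohol is never broken.

Step 7
Reactants: 10 (2R,3E)-5-methylhex-3-en-2-yl 2-[(1S,2R,5R)-2-ethenyl-6,6-dimethylbicyclo[3.1.1]heptan-2-yl]acetate
Product: 13 (2R,3S,4E)-2-[(1S,2R,5R)-2-ethenyl-6,6-dimethylbicyclo[3.1.1]heptan-2-yl]-3-(propan-2-yl)hex-4-enoic acid, via silyl ketene acetal 11 (not isolated), via trimethylsilyl ester 12 (not isolated)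
Conditions: LiN(i-Pr)2, THF, −78 °C; Me3SiCl/Et3N, −78 °C → rt, then 60 °C; 1 M HCl
Reagents that add atoms: none
Why: In this Ireland–Claisen rearrangement the kinetic lithium enolate is silylated on oxygen and the ketene acetal should rearrange through a chair transition state with the carbinol methyl group equatorial, so that the C–O stereocentre is transferred suprafacially to the new C–C stereocentre B2 (S) and the propenyl group is formed E; the B1 configuration follows from the ketene acetal geometry and is of no consequence because B1 is enolised again in step 11.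

Step 8
Reactants: 13 (2R,3S,4E)-2-[(1S,2R,5R)-2-ethenyl-6,6-dimethylbicyclo[3.1.1]heptan-2-yl]-3-(propan-2-yl)hex-4-enoic acid
Product: 14 methyl (2R,3S,4E)-2-[(1S,2R,5R)-2-ethenyl-6,6-dimethylbicyclo[3.1.1]heptan-2-yl]-3-(propan-2-yl)hex-4-enoate
Conditions: MeI, K2CO3, DMF, rt
Reagents that add atoms: iodomethane, CI
Why: SN2 O-alkylation of the potassium carboxylate with iodomethane is insensitive to the crowding at the α-carbon and should not epimerise B1 or B2.

Step 9
Reactants: 14 methyl (2R,3S,4E)-2-[(1S,2R,5R)-2-ethenyl-6,6-dimethylbicyclo[3.1.1]heptan-2-yl]-3-(propan-2-yl)hex-4-enoate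
Product: 15 methyl (1S,2R,4′S,5R,5′R)-6,6-dimethyl-4′-(propan-2-yl)spiro[bicyclo[3.1.1]heptane-2,1′-cyclopent[2]ene]-5′-carboxylate
Conditions: second-generation Grubbs catalyst RuCl2(=CHPh)(PCy3)(H2IMes) (5 mol %), CH2Cl2 (0.01 M), 40 °C
Reagents that add atoms: none
Why: The benzylidene of the precatalyst is exchanged for one alkene terminus of 14, the resulting ruthenium alkylidene adds across the second alkene in an intramolecular [2+2] cycloaddition, and cycloreversion of the ruthenacyclobutane releases the B3=B4 double bond while the chain-carrying alkylidene expels propene as the volatile co-product. The closest known reaction type is ring-closing metathesis of 1,6-dienes to cyclopentenes that carry one quaternary and one tertiary allylic carbon. Ring B closes as a five-membered carbocycle by union of the alkene carbons attached to B2 and to pinane C2, so the only new bond is the one ring B bond that is remote from every substituent. No stereocentre is created, and those at pinane C2, B1 and B2 are saturated carbons outside the reacting π systems, so they should keep their configuration. The step needs ring closure to outrun intermolecular cross-metathesis, which is secured by the fully substituted backbone that holds the vinyl and propenyl groups close together, by dilution and by the irreversible escape of propene. The methyl ester is a spectator that does not deactivate the catalyst.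

Step 10
Reactants: 15 methyl (1S,2R,4′S,5R,5′R)-6,6-dimethyl-4′-(propan-2-yl)spiro[bicyclo[3.1.1]heptane-2,1′-cyclopent[2]ene]-5′-carboxylate
Product: 16 methyl (1S,2S,2′R,3′R,5R)-6,6-dimethyl-3′-(propan-2-yl)spiro[bicyclo[3.1.1]heptane-2,1′-cyclopentane]-2′-carboxylate
Conditions: H2 (1 atm), Pd/C (10 wt %), EtOAc, rt
Reagents that add atoms: none
Why: Heterogeneous catalytic hydrogenation should saturate the cis-disubstituted cyclopentene without creating a stereocentre and without affecting the ester.

Step 11
Reactants: 16 methyl (1S,2S,2′R,3′R,5R)-6,6-dimethyl-3′-(propan-2-yl)spiro[bicyclo[3.1.1]heptane-2,1′-cyclopentane]-2′-carboxylate; 17 isobutyraldehyde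
Product: 18 aldol adduct of 16 carrying a 1-hydroxy-2-methylpropyl group on B1 trans to the B2 isopropyl group (carbinol epimers)
Conditions: LiN(i-Pr)2, THF, −78 → −20 °C; then 17, −78 °C; AcOH, −78 °C
Reagents that add atoms: none
Why: Aldol addition of the tetrasubstituted lithium ester enolate to the aldehyde should create the quaternary centre B1 with the hydroxyalkyl group entering on the ring B face opposite the isopropyl group of the adjacent carbon B2 (the face flanked by the B2 hydrogen and the pinane bridgehead C1), which puts the future position 5 carbon of ring A trans and the ester (future position 1) cis to isopropyl; the carbinol configuration is lost in step 12.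

Step 12
Reactants: 18 aldol adduct
Product: 19 β-keto ester with CO2CH3 (cis to isopropyl) and 2-methylpropanoyl (trans to isopropyl) on B1
Conditions: Dess–Martin periodinane, CH2Cl2, rt
Reagents that add atoms: none
Why: Dess–Martin oxidation of the hindered secondary alcohol under neutral conditions should give the β-keto ester without retro-aldol cleavage, and B1 cannot epimerise because it is quaternary.

Step 13
Reactants: 19 β-keto ester
Product: 21 spiro trione with ring A closed (drawn as the enol at ring A position 3), via diketo ester 20 (not isolated)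
Conditions: LiN(i-Pr)2, THF, −78 °C; EtCOCl (1.05 equiv), −78 → 0 °C; then KN(SiMe3)2 (2.2 equiv), 0 °C → rt; 1 M HCl
Reagents that add atoms: propanoyl chloride, CCC(=O)Cl
Why: Since B1 is quaternary, only the isopropyl methine of 19 can be enolised; Claisen-type C-acylation of this enolate with propanoyl chloride should give the 2,2-dimethyl-1,3-diketone 20, whose ethyl ketone enolate then attacks the methyl ester in a Dieckmann condensation that closes ring A and is driven by deprotonation of the acidic triketone.

Step 14
Reactants: 21 spiro trione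
Product: 22 target, (1S,2R,2′R,3′R,5R)-4″-methoxy-3″,5″,5″,6,6-pentamethyl-3′-(propan-2-yl)dispiro[bicyclo[3.1.1]heptane-2,1′-cyclopentane-2′,1″-cyclohexan]-3″-ene-2″,6″-dione
Conditions: Me3SiCHN2, MeOH/toluene, 0 °C → rt
Reagents that add atoms: (trimethylsilyl)diazomethane, C[Si](C)(C)C=[N+]=[N-]
Why: O-Methylation of the acidic enol by the diazoalkane (protonation, then methyl transfer to the enolate oxygen) should occur at the oxygen on ring A position 3, which is flanked only by the methyl groups of position 4, and not at the position 1 oxygen next to the crowded spiro carbon B1; a diazoalkane is chosen because it does not C-methylate position 2.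

## Compound list

1 | (+)-β-pinene, (1R,5R)-6,6-dimethyl-2-methylidenebicyclo[3.1.1]heptane | C=C1CC[C@@H]2C[C@H]1C2(C)C | starting material
2 | (−)-nopinone, (1S,5R)-6,6-dimethylbicyclo[3.1.1]heptan-2-one | O=C1CC[C@@H]2C[C@H]1C2(C)C | intermediate
3 | triethyl phosphonoacetate | CCOC(=O)CP(=O)(OCC)OCC | starting material
4 | ethyl (2E)-2-[(1S,5R)-6,6-dimethylbicyclo[3.1.1]heptan-2-ylidene]acetate (E drawn; any Z isomer is carried along) | CCOC(=O)/C=C1\CC[C@@H]2C[C@H]1C2(C)C | intermediate
5 | ethyl trimethylsilyl ketene acetal of 6 (not isolated) | CCOC(O[Si](C)(C)C)=C[C@@]1(C=C)CC[C@@H]2C[C@H]1C2(C)C | intermediate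
6 | ethyl 2-[(1S,2R,5R)-2-ethenyl-6,6-dimethylbicyclo[3.1.1]heptan-2-yl]acetate (vinyl on the C7 side) | CCOC(=O)C[C@@]1(C=C)CC[C@@H]2C[C@H]1C2(C)C | intermediate
7 | 2-[(1S,2R,5R)-2-ethenyl-6,6-dimethylbicyclo[3.1.1]heptan-2-yl]acetic acid | OC(=O)C[C@@]1(C=C)CC[C@@H]2C[C@H]1C2(C)C | intermediate
8 | (E)-5-methylhex-3-en-2-one | CC(=O)/C=C/C(C)C | starting material
9 | (2R,3E)-5-methylhex-3-en-2-ol | C[C@@H](O)/C=C/C(C)C | intermediate
10 | (2R,3E)-5-methylhex-3-en-2-yl 2-[(1S,2R,5R)-2-ethenyl-6,6-dimethylbicyclo[3.1.1]heptan-2-yl]acetate | C[C@H](/C=C/C(C)C)OC(=O)C[C@@]1(C=C)CC[C@@H]2C[C@H]1C2(C)C | intermediate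
11 | trimethylsilyl ketene acetal of 10, pinanyl group cis to the allyloxy oxygen (not isolated) | C[C@H](/C=C/C(C)C)O/C(O[Si](C)(C)C)=C\[C@@]1(C=C)CC[C@@H]2C[C@H]1C2(C)C | intermediate
12 | trimethylsilyl ester of 13 (not isolated) | C[Si](C)(C)OC(=O)[C@H]([C@@H](C(C)C)/C=C/C)[C@@]1(C=C)CC[C@@H]2C[C@H]1C2(C)C | intermediate
13 | (2R,3S,4E)-2-[(1S,2R,5R)-2-ethenyl-6,6-dimethylbicyclo[3.1.1]heptan-2-yl]-3-(propan-2-yl)hex-4-enoic acid | OC(=O)[C@H]([C@@H](C(C)C)/C=C/C)[C@@]1(C=C)CC[C@@H]2C[C@H]1C2(C)C | intermediate
14 | methyl (2R,3S,4E)-2-[(1S,2R,5R)-2-ethenyl-6,6-dimethylbicyclo[3.1.1]heptan-2-yl]-3-(propan-2-yl)hex-4-enoate (metathesis precursor) | COC(=O)[C@H]([C@@H](C(C)C)/C=C/C)[C@@]1(C=C)CC[C@@H]2C[C@H]1C2(C)C | intermediate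
15 | methyl (1S,2R,4′S,5R,5′R)-6,6-dimethyl-4′-(propan-2-yl)spiro[bicyclo[3.1.1]heptane-2,1′-cyclopent[2]ene]-5′-carboxylate (ring B with B3=B4; CO2CH3 on B1 trans to isopropyl on B2) | COC(=O)[C@@H]1[C@@H](C(C)C)C=C[C@@]12CC[C@@H]3C[C@H]2C3(C)C | intermediate
16 | methyl (1S,2S,2′R,3′R,5R)-6,6-dimethyl-3′-(propan-2-yl)spiro[bicyclo[3.1.1]heptane-2,1′-cyclopentane]-2′-carboxylate (ring B saturated) | COC(=O)[C@@H]1[C@@H](C(C)C)CC[C@@]12CC[C@@H]3C[C@H]2C3(C)C | intermediate
17 | isobutyraldehyde (2-methylpropanal) | CC(C)C=O | starting material
18 | aldol adduct: 16 with B1 quaternary, bearing CO2CH3 (cis to the B2 isopropyl) and 1-hydroxy-2-methylpropyl (trans to it); carbinol epimers | COC(=O)[C@@]1(C(O)C(C)C)[C@@H](C(C)C)CC[C@@]12CC[C@@H]3C[C@H]2C3(C)C | intermediate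
19 | β-keto ester: B1 bears CO2CH3 (cis to isopropyl) and 2-methylpropanoyl (trans to isopropyl) | COC(=O)[C@@]1(C(=O)C(C)C)[C@@H](C(C)C)CC[C@@]12CC[C@@H]3C[C@H]2C3(C)C | intermediate
20 | diketo ester: B1 bears CO2CH3 and 2,2-dimethyl-3-oxopentanoyl (not isolated) | COC(=O)[C@@]1(C(=O)C(C)(C)C(=O)CC)[C@@H](C(C)C)CC[C@@]12CC[C@@H]3C[C@H]2C3(C)C | intermediate
21 | spiro trione, ring A closed (carbonyls at ring A positions 1, 3 and 5; CH–CH3 at position 2; C(CH3)2 at position 4), drawn as the position 3 enol | OC1=C(C)C(=O)[C@@]2(C(=O)C1(C)C)[C@@H](C(C)C)CC[C@@]21CC[C@@H]2C[C@H]1C2(C)C | intermediate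
22 | CNP0307059.1, (1S,2R,2′R,3′R,5R)-4″-methoxy-3″,5″,5″,6,6-pentamethyl-3′-(propan-2-yl)dispiro[bicyclo[3.1.1]heptane-2,1′-cyclopentane-2′,1″-cyclohexan]-3″-ene-2″,6″-dione (ring A position 5 carbonyl trans to isopropyl; B1 on the C6 side of pinane C2) | COC1=C(C)C(=O)[C@@]2(C(=O)C1(C)C)[C@@H](C(C)C)CC[C@@]21CC[C@@H]2C[C@H]1C2(C)C | target

Total step count: 14.
Longest linear sequence: 13 steps (steps 1–4 and 6–14; step 5 is a one-step side branch).

## Steps most likely to fail

**Step 11.** Carbon–carbon bond formation at the enolate carbon, which is flanked by the quaternary pinane carbon and the isopropyl-bearing carbon, may be slower than proton transfer from the enolisable aldehyde. The crowded lithium aldolate may also revert by retro-aldol cleavage before it is quenched, so that 16 is recovered. The fallback sets out from 16. Its enolate is trapped with Me3SiCl (LiN(i-Pr)2, THF, −78 °C) and isolated by non-aqueous work-up as the methyl trimethylsilyl ketene acetal F1. F1 is then added to 17 with TiCl4 in CH2Cl2 at −78 °C (Mukaiyama aldol). This reaction runs through an open transition state and ends in an irreversible silyl and titanium transfer, so it does not depend on the stability of a lithium aldolate. The same face of B1, anti to isopropyl, should be attacked. The fallback comes back to the route at 18.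

**Step 13.** The tetrasubstituted enolate of the isopropyl ketone may be acylated on oxygen instead of carbon, which gives an enol ester that cannot close ring A. The fallback sets out from 19. Its lithium enolate (LiN(i-Pr)2, THF, −78 °C) is added to propanal at −78 °C, where only carbon–carbon bond formation is possible, to give the β-hydroxy ketone F2. Oxidation with Dess–Martin periodinane in CH2Cl2 then gives the diketo ester and the fallback comes back to the route at 20, which is isolated this time. It is cyclised to 21 with KN(SiMe3)2 in THF as in the second half of step 13.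

**Step 3.** Conjugate addition to the trisubstituted enoate, whose β-carbon is next to a bridgehead, may be so slow that 1,2-addition of the Grignard reagent to the ester or base-induced deconjugation of the enoate takes over. The fallback sets out from 4 and raises the electrophilicity of the acceptor. The ester is reduced with i-Bu2AlH (CH2Cl2, −78 °C) to the allylic alcohol F3 and oxidised with MnO2 (CH2Cl2, rt) to the enal F4. The same copper-catalysed vinyl addition with Me3SiCl, which is much faster on an enal, gives the silyl enol ether F5 from attack on the C7 face. Dilute HCl hydrolyses it to the aldehyde F6. Oxidation with NaClO2, NaH2PO4 and 2-methylbut-2-ene in t-BuOH/H2O (Pinnick oxidation) brings the fallback back to the route at acid 7.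

Further compounds
F1 | step 11 | methyl trimethylsilyl ketene acetal of ester 16 | COC(O[Si](C)(C)C)=C1[C@@H](C(C)C)CC[C@@]12CC[C@@H]3C[C@H]2C3(C)C
F2 | step 13 | β-hydroxy ketone: B1 bears CO2CH3 and 3-hydroxy-2,2-dimethylpentanoyl (carbinol epimers) | COC(=O)[C@@]1(C(=O)C(C)(C)C(O)CC)[C@@H](C(C)C)CC[C@@]12CC[C@@H]3C[C@H]2C3(C)C
F3 | step 3 | (2E)-2-[(1S,5R)-6,6-dimethylbicyclo[3.1.1]heptan-2-ylidene]ethan-1-ol | OC/C=C1\CC[C@@H]2C[C@H]1C2(C)C
F4 | step 3 | (2E)-2-[(1S,5R)-6,6-dimethylbicyclo[3.1.1]heptan-2-ylidene]acetaldehyde | O=C/C=C1\CC[C@@H]2C[C@H]1C2(C)C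
F5 | step 3 | trimethylsilyl enol ether of aldehyde F6 | C[Si](C)(C)OC=C[C@@]1(C=C)CC[C@@H]2C[C@H]1C2(C)C
F6 | step 3 | 2-[(1S,2R,5R)-2-ethenyl-6,6-dimethylbicyclo[3.1.1]heptan-2-yl]acetaldehyde | O=CC[C@@]1(C=C)CC[C@@H]2C[C@H]1C2(C)C
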